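**Remark on the chemistry (one assumption).** Atoms carry kaurane-type numbers: ring A is C1(=O), C2=C3, C4(CH3)2, C5(C6H2OH), C10; the lactone is C10–C20H2–O–C7(=O)–C8–C9; ring C is C8, C9, C11, C12, C13, C14; ring D is C8, C15, C16(C17), C13, C14. Cyclopentadiene esters 23, 24 and their fallback analogues are assumed to be mixtures of double-bond tautomers that interconvert by 1,5-hydrogen shifts; they are drawn as the reacting tautomer and handled cold, dilute and without storage.

## Retrosynthetic overview

1. Target 35 ← C16 hydration of the C15 exo-methylene ketone, singlet-oxygen ene/dehydration at C15=C16 and C1=C2, and removal of the C11 carbonyl ← cycloadduct 26.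
2. The strategy rests on this feature: ring D plus C14 is a cyclopentadiene whose termini C8 and C13 are spanned by C9–C11–C12, and C8 carries the lactone carbonyl C7, which serves as the tether. An oxyallyl (4+3) cycloaddition of 24 forms C8–C9 and C12–C13 and closes the δ-lactone, the seven-membered ring and ring C together.
3. 24 ← ring A hydroxy chloromethyl ketone 19 + cyclopentadienylidene ketene 22 (Wolff ring contraction of quinone diazide 21, which fixes the 1,3-relation of ester and methyl).
4. Ring A with C5/C10 ← lactone-enolate Claisen ring contraction of δ-lactone 10; its (S)-carbinol comes from a CBS reduction and its E-alkene from a Z-iodoenone by Stille coupling.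
5. Ring order: temporary δ-lactone 10 → ring A → lactone, ring C and ring D (bicyclo[3.2.1]octene) in the key step.

Key step: step 16

## Route

Step 1
Reactants: 1 3,3-dimethylglutaric anhydride
Product: 2 5-methoxy-3,3-dimethyl-5-oxopentanoic acid
Conditions: MeOH, reflux
Reagents that add atoms: methanol, CO
Why: Alcoholysis of a symmetric cyclic anhydride gives the half ester directly and creates no stereocentre.

Step 2
Reactants: 2 5-methoxy-3,3-dimethyl-5-oxopentanoic acid
Product: 3 methyl 5-chloro-3,3-dimethyl-5-oxopentanoate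
Conditions: (COCl)2, DMF (cat.), CH2Cl2, 0 °C → rt
Reagents that add atoms: oxalyl chloride, O=C(Cl)C(=O)Cl
Why: Acid chloride formation by Vilsmeier-type activation leaves the methyl ester untouched.

Step 3
Reactants: 4 propargyl alcohol
Product: 5 1-methoxy-4-[(prop-2-yn-1-yloxy)methyl]benzene
Conditions: NaH, THF, 0 °C; 4-methoxybenzyl chloride, Bu4NI (cat.), rt
Reagents that add atoms: 4-methoxybenzyl chloride, COc1ccc(CCl)cc1
Why: Williamson etherification of the alkoxide with a benzylic chloride installs the PMB group that later frees C20–OH under neutral conditions.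

Step 4
Reactants: 3 methyl 5-chloro-3,3-dimethyl-5-oxopentanoate; 5 1-methoxy-4-[(prop-2-yn-1-yloxy)methyl]benzene
Product: 6 methyl 8-[(4-methoxybenzyl)oxy]-3,3-dimethyl-5-oxooct-6-ynoate
Conditions: PdCl2(PPh3)2 (2 mol%), CuI (4 mol%), Et3N, THF, rt
Reagents that add atoms: none
Why: Acyl Sonogashira coupling of an acid chloride with a terminal alkyne gives the ynone (C2 carbonyl, C1≡C10, C20) without touching the ester.

Step 5
Reactants: 6 methyl 8-[(4-methoxybenzyl)oxy]-3,3-dimethyl-5-oxooct-6-ynoate
Product: 7 methyl (Z)-7-iodo-8-[(4-methoxybenzyl)oxy]-3,3-dimethyl-5-oxooct-6-enoate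
Conditions: NaI, AcOH, rt
Reagents that add atoms: sodium iodide, [Na+].[I-]
Why: Conjugate hydroiodination of an ynone proceeds by anti addition of H and I, so iodine should end on C10 cis to the acyl group (Z).

Step 6
Reactants: 7 methyl (Z)-7-iodo-8-[(4-methoxybenzyl)oxy]-3,3-dimethyl-5-oxooct-6-enoate
Product: 8 methyl (5S,6Z)-5-hydroxy-7-iodo-8-[(4-methoxybenzyl)oxy]-3,3-dimethyloct-6-enoate
Conditions: (R)-2-methyl-CBS-oxazaborolidine (20 mol%), catecholborane, toluene, −78 °C
Reagents that add atoms: none
Why: Corey–Bakshi–Shibata reduction in which the alkenyl group acts as the large substituent, so the (R)-catalyst should give the (S)-carbinol at C2; any lactone formed on work-up converges in step 7.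

Step 7
Reactants: 8 methyl (5S,6Z)-5-hydroxy-7-iodo-8-[(4-methoxybenzyl)oxy]-3,3-dimethyloct-6-enoate
Product: 10 (6S)-6-[(1E)-2-{[(4-methoxybenzyl)oxy]methyl}penta-1,4-dien-1-yl]-4,4-dimethyloxan-2-one, via hydroxy dienoate 9 (not isolated)
Conditions: allyltributylstannane, Pd2(dba)3 (2.5 mol%), AsPh3, CuI (10 mol%), DMF, rt; then PPTS (cat.), toluene, 60 °C
Reagents that add atoms: allyltributylstannane, C=CC[Sn](CCCC)(CCCC)CCCC
Why: Stille coupling replaces iodine with retention, so the allyl arm (C9–C11=C12) is cis to C2 and C20 trans (E), and acid then closes the δ-lactone, helped by the gem-dimethyl group.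

Step 8
Reactants: 10 (6S)-6-[(1E)-2-{[(4-methoxybenzyl)oxy]methyl}penta-1,4-dien-1-yl]-4,4-dimethyloxan-2-one
Product: 13 (1R,2S)-2-allyl-2-{[(4-methoxybenzyl)oxy]methyl}-6,6-dimethylcyclohex-3-ene-1-carboxylic acid, via silyl ketene acetal 11 (not isolated), via trimethylsilyl ester 12 (not isolated)
Conditions: LiN(iPr)2 (LDA), TMSCl, THF, −78 °C; then toluene, 105 °C; then 1 M HCl
Reagents that add atoms: none
Why: Ireland–Claisen rearrangement of a lactone silyl ketene acetal (ring contraction) can only pass through a boat-like bridged transition state, so the C2–O stereocentre and the E-alkene geometry should be relayed to C5 (R) and the quaternary C10 (S) with C6 cis to C20, while the C1=C2 alkene is formed.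

Step 9
Reactants: 13 (1R,2S)-2-allyl-2-{[(4-methoxybenzyl)oxy]methyl}-6,6-dimethylcyclohex-3-ene-1-carboxylic acid
Product: 14 [(1R,2S)-2-allyl-2-{[(4-methoxybenzyl)oxy]methyl}-6,6-dimethylcyclohex-3-en-1-yl]methanol
Conditions: LiAlH4, THF, 0 °C → reflux
Reagents that add atoms: none
Why: Hydride reduction of the carboxylic acid gives the C6 alcohol; ether and alkenes are inert.

Step 10
Reactants: 14 [(1R,2S)-2-allyl-2-{[(4-methoxybenzyl)oxy]methyl}-6,6-dimethylcyclohex-3-en-1-yl]methanol
Product: 15 tert-butyl{[(1R,2S)-2-allyl-2-{[(4-methoxybenzyl)oxy]methyl}-6,6-dimethylcyclohex-3-en-1-yl]methoxy}dimethylsilane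
Conditions: TBSCl, imidazole, DMF, rt
Reagents that add atoms: tert-butyldimethylsilyl chloride, CC(C)(C)[Si](C)(C)Cl
Why: Silylation of the primary alcohol gives a C6 ether that survives every later step and is removed last.

Step 11
Reactants: 15 tert-butyl{[(1R,2S)-2-allyl-2-{[(4-methoxybenzyl)oxy]methyl}-6,6-dimethylcyclohex-3-en-1-yl]methoxy}dimethylsilane
Product: 16 1-[(1S,6R)-6-{[(tert-butyldimethylsilyl)oxy]methyl}-1-{[(4-methoxybenzyl)oxy]methyl}-5,5-dimethylcyclohex-2-en-1-yl]propan-2-one
Conditions: PdCl2 (10 mol%), CuCl, O2 (1 atm), DMF/H2O, rt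
Reagents that add atoms: water, O
Why: Tsuji–Wacker oxidation converts the terminal alkene into the methyl ketone (C11), while the hindered internal ring alkene does not react.

Step 12
Reactants: 16 1-[(1S,6R)-6-{[(tert-butyldimethylsilyl)oxy]methyl}-1-{[(4-methoxybenzyl)oxy]methyl}-5,5-dimethylcyclohex-2-en-1-yl]propan-2-one
Product: 18 1-chloro-3-[(1S,6R)-6-{[(tert-butyldimethylsilyl)oxy]methyl}-1-{[(4-methoxybenzyl)oxy]methyl}-5,5-dimethylcyclohex-2-en-1-yl]propan-2-one, via silyl enol ether 17 (not isolated)
Conditions: LiN(SiMe3)2 (LiHMDS), TMSCl, THF, −78 °C; then N-chlorosuccinimide, NaHCO3, THF, −78 → 0 °C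
Reagents that add atoms: N-chlorosuccinimide, O=C1CCC(=O)N1Cl
Why: Kinetic deprotonation takes the methyl (C12) protons and not the neopentyl C9 protons, and chlorination of the resulting terminal silyl enol ether is regiospecific.

Step 13
Reactants: 18 1-chloro-3-[(1S,6R)-6-{[(tert-butyldimethylsilyl)oxy]methyl}-1-{[(4-methoxybenzyl)oxy]methyl}-5,5-dimethylcyclohex-2-en-1-yl]propan-2-one
Product: 19 1-chloro-3-[(1S,6R)-6-{[(tert-butyldimethylsilyl)oxy]methyl}-1-(hydroxymethyl)-5,5-dimethylcyclohex-2-en-1-yl]propan-2-one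
Conditions: DDQ, CH2Cl2/pH 7 buffer, 0 °C
Reagents that add atoms: none
Why: Oxidative cleavage of the PMB ether is neutral, so the base-sensitive chloromethyl ketone and the silyl ether survive; 19 is used at once.

Step 14
Reactants: 20 2-amino-4-methylphenol
Product: 21 6-diazo-4-methylcyclohexa-2,4-dien-1-one
Conditions: NaNO2, aq. HCl, 0 °C; then NaHCO3 to pH 7, extraction into CH2Cl2, dark, 0 °C
Reagents that add atoms: sodium nitrite, [Na+].[O-]N=O
Why: Diazotisation of an ortho-aminophenol followed by deprotonation gives the ortho-quinone diazide.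

Step 15
Reactants: 19 1-chloro-3-[(1S,6R)-6-{[(tert-butyldimethylsilyl)oxy]methyl}-1-(hydroxymethyl)-5,5-dimethylcyclohex-2-en-1-yl]propan-2-one; 21 6-diazo-4-methylcyclohexa-2,4-dien-1-one
Product: 24 {(1S,6R)-6-{[(tert-butyldimethylsilyl)oxy]methyl}-1-(3-chloro-2-oxopropyl)-5,5-dimethylcyclohex-2-en-1-yl}methyl 3-methylcyclopenta-1,3-diene-1-carboxylate, via ketene 22 (not isolated), via 5H-tautomer ester 23 (not isolated)
Conditions: 21 (3 equiv, in portions), hν (365 nm), dry CH2Cl2, −20 °C; kept as a cold dilute solution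
Reagents that add atoms: none
Why: Photochemical Wolff rearrangement of the quinone diazide (Süs ring contraction) gives a cyclopentadienylidene ketene that the neopentyl alcohol should trap without base, which the chloromethyl ketone requires; the ring contraction fixes ester and methyl in a 1,3-relation and 1,5-hydrogen shifts then give the conjugated diene ester.

Step 16
Reactants: 24 {(1S,6R)-6-{[(tert-butyldimethylsilyl)oxy]methyl}-1-(3-chloro-2-oxopropyl)-5,5-dimethylcyclohex-2-en-1-yl}methyl 3-methylcyclopenta-1,3-diene-1-carboxylate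
Product: 26 lactone-fused bicyclo[3.2.1]oct-6-en-3-one (C11 ketone; C15=C16 alkene; C10 on the C14 side of C8; H-9 cis to C5; C6–OTBS), via oxyallyl cation 25 (not isolated)
Conditions: Et3N (2 equiv), Et3NH·OTf (10 equiv), CF3CH2OH, 0.005 M, 0 °C → rt
Reagents that add atoms: none
Why: Proposed new method: Et3N should enolise the ketone towards C9 and chloride then leaves C12, giving the oxyallyl cation 25, whose unhindered terminus C12 bonds to C13 (the δ-carbon of the dienoate, giving a methyl-stabilised allyl cation) before C9 closes onto C8, that is a stepwise or strongly asynchronous (4+3) cycloaddition; the ammonium buffer keeps the acidic diene C–H largely protonated while still letting the diene tautomers equilibrate, so that the 1-carboxylate-3-methyl tautomer, the only one that gives the C16-stabilised cation, can react. The closest known reaction type is the Föhlisch (4+3) cycloaddition of α-chloro ketones with cyclopentadienes or furans in trifluoroethanol, including intramolecular cases with all-carbon tethers; an ester tether ending on the terminus of a cyclopentadienecarboxylate has not been shown. The seven-membered ring (C8, C9, C11, C12, C13, C16, C15) closes by the (4+3) union, ring C (C8, C9, C11, C12, C13, C14) follows because C14 is the one-carbon bridge of the diene, and the δ-lactone (C7, O, C20, C10, C9, C8) closes as a six-membered ring when the tethered terminus C9 bonds to C8 with the ester in its s-cis form, the quaternary C10 favouring closure. C8 and C13 are set together by suprafacial addition to one face of the diene, and C9 by the face of the planar oxyallyl terminus that meets C8. The step needs H-9 cis to C5 on the new lactone, which a chair-like closure with the bulky C5 branch equatorial and C1 axial should secure, and it needs C10 on the C14 side of C8 (anti to C15), which requires the extended arrangement of the Z-configured oxyallyl terminus (C11=O turned towards C14 and away from C15=C16). This second requirement is biased only by the short tether (C10 nearly eclipses C7 in that arrangement, which suits the planar ester) and is the open point of the route.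

Step 17
Reactants: 26 lactone-fused bicyclo[3.2.1]oct-6-en-3-one (C11 ketone)
Product: 28 C11-deoxy lactone diene (C1=C2 and C15=C16 alkenes; C6–OTBS), via tosylhydrazone 27 (not isolated)
Conditions: TsNHNH2, MeOH, 50 °C; then catecholborane, CHCl3, 0 °C; then NaOAc·3H2O, 60 °C
Reagents that add atoms: none
Why: Tosylhydrazone formation and Kabalka (Caglioti-type) reduction remove the C11 carbonyl without base, so the epimerisable C9 next to the ketone is not disturbed and lactone, alkenes and silyl ether are kept.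

Step 18
Reactants: 28 C11-deoxy lactone diene
Product: 32 bis-enone (C1 ketone with C2=C3; C15 ketone with C16=C17 methylene; C6–OTBS), via C15 hydroperoxide 29 (not isolated), via mono-enone 30 (not isolated), via C1 hydroperoxide 31 (not isolated)
Conditions: O2, tetraphenylporphyrin (cat.), visible light, Ac2O, pyridine, DMAP (cat.), CH2Cl2, 0 °C → rt
Reagents that add atoms: oxygen, O=O
Why: Schenck ene reaction of singlet oxygen with in situ Kornblum–DeLaMare-type dehydration of each allylic hydroperoxide; only the C17 hydrogens (C8 quaternary, C13 bridgehead) and only the C3 hydrogens (C10 quaternary) can be abstracted, so oxygen must enter at C15 and at C1.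

Step 19
Reactants: 32 bis-enone
Product: 34 C16-hydroxy C15-ketone (ketol) with ring A enone and C6–OTBS, via C16 hydroperoxide 33 (not isolated)
Conditions: Mn(dpm)3 (dpm = dipivaloylmethanate, 20 mol%), PhSiH3, O2 (1 atm), iPrOH/CH2Cl2, 0 °C; then P(OEt)3
Reagents that add atoms: oxygen, O=O
Why: Mukaiyama-type hydration by hydrogen-atom transfer from a manganese hydride to the 1,1-disubstituted exo-methylene enone gives the tertiary C16 radical, which O2 should trap from the exo face (side of the C14 bridge) to set the C16 hydroxyl; the ring A enone, 1,2-disubstituted with a neopentyl β-carbon, should react far more slowly.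

Step 20
Reactants: 34 C16-hydroxy C15-ketone with C6–OTBS
Product: 35 CNP0530135.1 (5R,8S,9S,10S,13R,16S in the numbering used here)
Conditions: HF·pyridine, pyridine, THF, 0 °C → rt
Reagents that add atoms: none
Why: Fluoride-mediated cleavage of the primary silyl ether under mildly acidic conditions avoids retro-Claisen opening of the β-keto lactone and α-ketol rearrangement.

## Compound list

1 | 3,3-dimethylglutaric anhydride | CC1(C)CC(=O)OC(=O)C1 | starting material
2 | 5-methoxy-3,3-dimethyl-5-oxopentanoic acid | COC(=O)CC(C)(C)CC(=O)O | intermediate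
3 | methyl 5-chloro-3,3-dimethyl-5-oxopentanoate | COC(=O)CC(C)(C)CC(=O)Cl | intermediate
4 | propargyl alcohol | OCC#C | starting material
5 | 1-methoxy-4-[(prop-2-yn-1-yloxy)methyl]benzene | C#CCOCc1ccc(OC)cc1 | intermediate
6 | methyl 8-[(4-methoxybenzyl)oxy]-3,3-dimethyl-5-oxooct-6-ynoate | COC(=O)CC(C)(C)CC(=O)C#CCOCc1ccc(OC)cc1 | intermediate
7 | methyl (Z)-7-iodo-8-[(4-methoxybenzyl)oxy]-3,3-dimethyl-5-oxooct-6-enoate | COC(=O)CC(C)(C)CC(=O)/C=C(\I)COCc1ccc(OC)cc1 | intermediate
8 | methyl (5S,6Z)-5-hydroxy-7-iodo-8-[(4-methoxybenzyl)oxy]-3,3-dimethyloct-6-enoate | COC(=O)CC(C)(C)C[C@H](O)/C=C(\I)COCc1ccc(OC)cc1 | intermediate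
9 | methyl (5S,6E)-5-hydroxy-7-{[(4-methoxybenzyl)oxy]methyl}-3,3-dimethyldeca-6,9-dienoate | COC(=O)CC(C)(C)C[C@H](O)/C=C(\CC=C)COCc1ccc(OC)cc1 | intermediate (not isolated)
10 | (6S)-6-[(1E)-2-{[(4-methoxybenzyl)oxy]methyl}penta-1,4-dien-1-yl]-4,4-dimethyloxan-2-one | O=C1CC(C)(C)C[C@@H](/C=C(\CC=C)COCc2ccc(OC)cc2)O1 | intermediate
11 | trimethylsilyl ketene acetal of lactone 10 | C[Si](C)(C)OC1=CC(C)(C)C[C@@H](/C=C(\CC=C)COCc2ccc(OC)cc2)O1 | intermediate (not isolated)
12 | trimethylsilyl ester of acid 13 | CC1(C)CC=C[C@](CC=C)(COCc2ccc(OC)cc2)[C@@H]1C(=O)O[Si](C)(C)C | intermediate (not isolated)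
13 | (1R,2S)-2-allyl-2-{[(4-methoxybenzyl)oxy]methyl}-6,6-dimethylcyclohex-3-ene-1-carboxylic acid | CC1(C)CC=C[C@](CC=C)(COCc2ccc(OC)cc2)[C@@H]1C(=O)O | intermediate
14 | [(1R,2S)-2-allyl-2-{[(4-methoxybenzyl)oxy]methyl}-6,6-dimethylcyclohex-3-en-1-yl]methanol | CC1(C)CC=C[C@](CC=C)(COCc2ccc(OC)cc2)[C@@H]1CO | intermediate
15 | TBS ether of 14 | CC1(C)CC=C[C@](CC=C)(COCc2ccc(OC)cc2)[C@@H]1CO[Si](C)(C)C(C)(C)C | intermediate
16 | ring A methyl ketone (C11 ketone; C20–OPMB; C6–OTBS) | CC1(C)CC=C[C@](CC(C)=O)(COCc2ccc(OC)cc2)[C@@H]1CO[Si](C)(C)C(C)(C)C | intermediate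
17 | terminal trimethylsilyl enol ether of 16 | CC1(C)CC=C[C@](CC(=C)O[Si](C)(C)C)(COCc2ccc(OC)cc2)[C@@H]1CO[Si](C)(C)C(C)(C)C | intermediate (not isolated)
18 | ring A chloromethyl ketone (C20–OPMB; C6–OTBS) | CC1(C)CC=C[C@](CC(=O)CCl)(COCc2ccc(OC)cc2)[C@@H]1CO[Si](C)(C)C(C)(C)C | intermediate
19 | ring A hydroxy chloromethyl ketone (C20–OH; C6–OTBS) | CC1(C)CC=C[C@](CC(=O)CCl)(CO)[C@@H]1CO[Si](C)(C)C(C)(C)C | intermediate
20 | 2-amino-4-methylphenol | Cc1ccc(O)c(N)c1 | starting material
21 | 6-diazo-4-methylcyclohexa-2,4-dien-1-one | CC1=CC(=[N+]=[N-])C(=O)C=C1 | intermediate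
22 | (3-methylcyclopenta-2,4-dien-1-ylidene)methanone (ketene) | CC1=CC(=C=O)C=C1 | intermediate (not isolated)
23 | 3-methylcyclopenta-2,4-diene-1-carboxylate of 19 (5H tautomer; ring sp3 carbon either epimer) | CC1(C)CC=C[C@](CC(=O)CCl)(COC(=O)C2C=CC(C)=C2)[C@@H]1CO[Si](C)(C)C(C)(C)C | intermediate (not isolated)
24 | 3-methylcyclopenta-1,3-diene-1-carboxylate of 19 (key-step precursor) | CC1(C)CC=C[C@](CC(=O)CCl)(COC(=O)C2=CC(C)=CC2)[C@@H]1CO[Si](C)(C)C(C)(C)C | intermediate
25 | oxyallyl cation (zwitterion) from 24 | CC1(C)CC=C[C@](C=C([O-])[CH2+])(COC(=O)C2=CC(C)=CC2)[C@@H]1CO[Si](C)(C)C(C)(C)C | intermediate (not isolated)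
26 | lactone-fused bicyclo[3.2.1]oct-6-en-3-one (key-step product) | CC1(C)CC=C[C@]2(COC(=O)[C@@]34C[C@@H](CC(=O)[C@H]32)C(C)=C4)[C@@H]1CO[Si](C)(C)C(C)(C)C | intermediate
27 | C11 tosylhydrazone of 26 | CC1(C)CC=C[C@]2(COC(=O)[C@@]34C[C@@H](CC(=NNS(=O)(=O)c5ccc(C)cc5)[C@H]32)C(C)=C4)[C@@H]1CO[Si](C)(C)C(C)(C)C | intermediate (not isolated)
28 | C11-deoxy lactone diene | CC1(C)CC=C[C@]2(COC(=O)[C@@]34C[C@@H](CC[C@H]32)C(C)=C4)[C@@H]1CO[Si](C)(C)C(C)(C)C | intermediate
29 | C15 hydroperoxide with C16=C17 methylene (C15 either epimer) | CC1(C)CC=C[C@]2(COC(=O)[C@@]34C[C@@H](CC[C@H]32)C(=C)C4OO)[C@@H]1CO[Si](C)(C)C(C)(C)C | intermediate (not isolated)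
30 | mono-enone (C15 ketone with C16=C17; ring A alkene intact) | CC1(C)CC=C[C@]2(COC(=O)[C@@]34C[C@@H](CC[C@H]32)C(=C)C4=O)[C@@H]1CO[Si](C)(C)C(C)(C)C | intermediate (not isolated)
31 | C1 hydroperoxide with C2=C3 (C1 either epimer) | CC1(C)C=CC(OO)[C@]2(COC(=O)[C@@]34C[C@@H](CC[C@H]32)C(=C)C4=O)[C@@H]1CO[Si](C)(C)C(C)(C)C | intermediate (not isolated)
32 | bis-enone | CC1(C)C=CC(=O)[C@]2(COC(=O)[C@@]34C[C@@H](CC[C@H]32)C(=C)C4=O)[C@@H]1CO[Si](C)(C)C(C)(C)C | intermediate
33 | C16 hydroperoxide of 34 | CC1(C)C=CC(=O)[C@]2(COC(=O)[C@@]34C[C@@H](CC[C@H]32)[C@](C)(OO)C4=O)[C@@H]1CO[Si](C)(C)C(C)(C)C | intermediate (not isolated)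
34 | C6-O-TBS ether of the target | CC1(C)C=CC(=O)[C@]2(COC(=O)[C@@]34C[C@@H](CC[C@H]32)[C@](C)(O)C4=O)[C@@H]1CO[Si](C)(C)C(C)(C)C | intermediate
35 | CNP0530135.1 | CC1(C)C=CC(=O)[C@]2(COC(=O)[C@@]34C[C@@H](CC[C@H]32)[C@](C)(O)C4=O)[C@@H]1CO | target

## Step count and risks

Total step count: 20. Longest linear sequence: 18 steps (steps 1, 2, 4–13 and 15–20, from anhydride 1).

**Step 16 (key step, proposed new method).** Three processes may defeat it. The oxyallyl cation may be captured by the solvent, or by the cyclopentadienide formed when the amine ionises the diene C–H, before it reaches the neutral diene. The s-cis ester conformer needed for closure may be too little populated. The addition may run through the compact arrangement, which would join the bicycle to C10 in the opposite sense.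
Fallback with known chemistry, from 18 back to 26: the tether is given up and the lactone is closed afterwards. Chloromethyl ketone 18 is treated under the same Föhlisch conditions with an excess of methyl 3-methylcyclopenta-1,3-diene-1-carboxylate F1 (made by irradiating 21 in methanol and used cold); intermolecular oxyallyl (4+3) cycloaddition with cyclopentadienes is an established reaction type. The isomers are separated at the stage of the bicyclic keto ester F2. DDQ removes the PMB group to give hydroxy ester F3, and acid-catalysed lactonisation (camphorsulfonic acid, benzene, 60 °C) with loss of methanol returns to 26.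

**Step 15 (ester formation).** The γ-hydroxy chloromethyl ketone 19 may rest as its cyclic hemiketal, so that acylation goes to the hemiketal hydroxyl, or it may cyclise by O-alkylation; the ketene may also be consumed by the diazide or by the diene product.
Fallback, from 18 back to 24: the ketone is masked at the alcohol level during ester formation and the ester is made by carbonylation instead of through the ketene. NaBH4 reduces 18 to chlorohydrin F4 (C11 either epimer), TESOTf/2,6-lutidine gives triethylsilyl ether F5, and DDQ frees the C20 alcohol F6. Alkoxycarbonylation of 4-methylcyclopenta-1,3-dien-2-yl triflate F7 (from 3-methylcyclopent-2-en-1-one, LDA, PhNTf2) with F6 under CO with Pd(OAc)2/dppf and Et3N gives, after tautomer equilibration, diene ester F8. PPTS/MeOH removes the triethylsilyl group to give chlorohydrin ester F9, and Dess–Martin periodinane oxidises it to 24.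

**Step 18 (double photooxygenation).** The ene reaction of the hindered cis-disubstituted ring A alkene is slow, so the exo-methylene enone formed first may degrade under prolonged irradiation, or conversion of ring A may stay incomplete.
Fallback, from 28 back to 34: ring A is oxidised by an epoxide route after the D-ring chemistry. Short irradiation under the conditions of step 18 is stopped at mono-enone 30, which is isolated and hydrated as in step 19 to ketol F10. mCPBA epoxidises the ring A alkene to F11, sodium phenylselenide opens the epoxide at C2 to hydroxy selenide F12, and H2O2 gives by selenoxide elimination the allylic alcohol F13 (C1–OH, C2=C3). Dess–Martin periodinane then gives 34.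

## Further compounds

F1 | step 16 | methyl 3-methylcyclopenta-1,3-diene-1-carboxylate | COC(=O)C1=CC(C)=CC1
F2 | step 16 | intermolecular (4+3) adduct: methyl bicyclo[3.2.1]oct-6-en-3-one-1-carboxylate carrying ring A at C9 (C20–OPMB; C6–OTBS) | COC(=O)[C@@]34C[C@@H](CC(=O)[C@H]3[C@]2(COCc5ccc(OC)cc5)C=CCC(C)(C)[C@H]2CO[Si](C)(C)C(C)(C)C)C(C)=C4
F3 | step 16 | hydroxy ester from F2 (C20–OH) | COC(=O)[C@@]34C[C@@H](CC(=O)[C@H]3[C@]2(CO)C=CCC(C)(C)[C@H]2CO[Si](C)(C)C(C)(C)C)C(C)=C4
F4 | step 15 | chlorohydrin from 18 (C11 either epimer) | CC1(C)CC=C[C@](CC(O)CCl)(COCc2ccc(OC)cc2)[C@@H]1CO[Si](C)(C)C(C)(C)C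
F5 | step 15 | triethylsilyl ether of F4 | CC1(C)CC=C[C@](CC(CCl)O[Si](CC)(CC)CC)(COCc2ccc(OC)cc2)[C@@H]1CO[Si](C)(C)C(C)(C)C
F6 | step 15 | C20 alcohol from F5 | CC1(C)CC=C[C@](CC(CCl)O[Si](CC)(CC)CC)(CO)[C@@H]1CO[Si](C)(C)C(C)(C)C
F7 | step 15 | 4-methylcyclopenta-1,3-dien-2-yl trifluoromethanesulfonate | CC1=CC(OS(=O)(=O)C(F)(F)F)=CC1
F8 | step 15 | 3-methylcyclopenta-1,3-diene-1-carboxylate of F6 | CC1(C)CC=C[C@](CC(CCl)O[Si](CC)(CC)CC)(COC(=O)C2=CC(C)=CC2)[C@@H]1CO[Si](C)(C)C(C)(C)C
F9 | step 15 | chlorohydrin diene ester from F8 | CC1(C)CC=C[C@](CC(O)CCl)(COC(=O)C2=CC(C)=CC2)[C@@H]1CO[Si](C)(C)C(C)(C)C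
F10 | step 18 | C16-hydroxy C15-ketone with ring A alkene intact | CC1(C)CC=C[C@]2(COC(=O)[C@@]34C[C@@H](CC[C@H]32)[C@](C)(O)C4=O)[C@@H]1CO[Si](C)(C)C(C)(C)C
F11 | step 18 | C1–C2 epoxide of F10 (epoxide face not assigned) | CC1(C)CC2OC2[C@]3(COC(=O)[C@@]54C[C@@H](CC[C@H]53)[C@](C)(O)C4=O)[C@@H]1CO[Si](C)(C)C(C)(C)C
F12 | step 18 | C1-hydroxy C2-phenylselanyl compound (C1 and C2 not assigned) | CC1(C)CC([Se]c6ccccc6)C(O)[C@]3(COC(=O)[C@@]54C[C@@H](CC[C@H]53)[C@](C)(O)C4=O)[C@@H]1CO[Si](C)(C)C(C)(C)C
F13 | step 18 | C1 allylic alcohol with C2=C3 (C1 not assigned) | CC1(C)C=CC(O)[C@]3(COC(=O)[C@@]54C[C@@H](CC[C@H]53)[C@](C)(O)C4=O)[C@@H]1CO[Si](C)(C)C(C)(C)C
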